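**Retrosynthetic overview**
1. Target 29 ⇒ 8β-tigloyloxycostunolide 27: both oxiranes go in last by peripheral epoxidation of the crown conformer; the tiglate comes from acylation of eupatolide 25.
2. 25 ⇒ (E,E)-germacradiene 17: 6,12-lactone by oxidative lactonization, C13 by α-methylenation.
3. Key step, replacing the usual C6–C7 allylation macrocyclization: 17 ⇒ trans-1-vinyl-2-isopropenylcyclohexanol 13 by anionic oxy-Cope ring expansion (C5–C10 broken, C2–C3 formed, 4E set); the enolate oxygen is exchanged for the C14 methyl via the enol triflate (1(10)E set).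
4. Cyclohexanone 11 ⇒ cyclopentene 3 by dibromocarbene one-carbon ring expansion; isopropenyl by Suzuki coupling, C6–O by conjugate borylation.
5. C7/C8 come from commercial lactone 1. Ring order: cyclopentene (bought) → cyclohexenone → cyclodecadiene → γ-lactone → two oxiranes.

Assumption: 1, 7, 12 and 26 are purchased; germacrane numbering is used in the comments; C1 of 5 is drawn as the expected major epimer, and C3 of 22/23 and the anomeric carbon of 19 are left undefined because all are destroyed later (TBS = tert-butyldimethylsilyl, TES = triethylsilyl).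

**Step 1**
Reactants: 1 (1R,5S)-2-oxabicyclo[3.3.0]oct-6-en-3-one
Product: 2 (1R,2S)-2-(2-hydroxyethyl)cyclopent-3-en-1-ol
Conditions: LiAlH4, THF, 0 °C → rt; Fieser work-up
Reagents that add atoms: none
Why: Hydride reduction of the lactone to the 1,4-diol touches no stereocentre, so the cis C7/C8 pair of the chiral-pool lactone is carried on unchanged.

**Step 2**
Reactants: 2 (1R,2S)-2-(2-hydroxyethyl)cyclopent-3-en-1-ol
Product: 3 (1R,2S)-1-(TBSO)-2-[2-(TBSO)ethyl]cyclopent-3-ene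
Conditions: TBSCl (2.5 equiv), imidazole, DMF, rt
Reagents that add atoms: tert-butyldimethylsilyl chloride, CC(C)(C)[Si](C)(C)Cl
Why: Standard bis-silylation gives base-stable ethers that survive the carbene, organometallic and KH steps and that can later be told apart as primary versus secondary.

**Step 3**
Reactants: 3 (1R,2S)-1-(TBSO)-2-[2-(TBSO)ethyl]cyclopent-3-ene
Product: 5 (1R,4S,5R)-2-bromo-5-(TBSO)-4-[2-(TBSO)ethyl]cyclohex-2-en-1-ol, via dibromocyclopropane 4 (not isolated)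
Conditions: CHBr3, KOtBu, pentane, −10 → 0 °C; then AgBF4, NaHCO3, acetone–H2O (9:1), 0 °C → rt, dark
Reagents that add atoms: bromoform, BrC(Br)Br; water, O
Why: Dibromocarbene cyclopropanation on the face anti to the two cis substituents, then silver-assisted disrotatory electrocyclic ring opening of the gem-dibromocyclopropane to a 2-bromocyclohexenyl cation; water captures the terminus remote from the branched carbon, and the new carbinol centre is removed in step 4.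

**Step 4**
Reactants: 5 (1R,4S,5R)-2-bromo-5-(TBSO)-4-[2-(TBSO)ethyl]cyclohex-2-en-1-ol
Product: 6 (4S,5R)-2-bromo-5-(TBSO)-4-[2-(TBSO)ethyl]cyclohex-2-en-1-one
Conditions: Dess–Martin periodinane, CH2Cl2, 0 °C → rt
Reagents that add atoms: none
Why: Dess–Martin oxidation of the allylic alcohol gives the α-bromoenone under non-basic conditions, so the β-silyloxy ketone does not eliminate.

**Step 5**
Reactants: 6 (4S,5R)-2-bromo-5-(TBSO)-4-[2-(TBSO)ethyl]cyclohex-2-en-1-one; 7 isopropenylboronic acid pinacol ester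
Product: 8 (4S,5R)-5-(TBSO)-4-[2-(TBSO)ethyl]-2-(prop-1-en-2-yl)cyclohex-2-en-1-one
Conditions: Pd(PhCN)2Cl2 (5 mol%), AsPh3 (10 mol%), Ag2O, THF–H2O (8:1), rt
Reagents that add atoms: none
Why: Suzuki–Miyaura coupling of the α-haloenone under near-neutral silver-oxide conditions places the future C4/C15/C3 unit on C5 without epimerizing C7 or eliminating the C8 silyloxy group.

**Step 6**
Reactants: 8 (4S,5R)-5-(TBSO)-4-[2-(TBSO)ethyl]-2-(prop-1-en-2-yl)cyclohex-2-en-1-one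
Product: 10 (2R,3S,4S,5R)-5-(TBSO)-4-[2-(TBSO)ethyl]-3-hydroxy-2-(prop-1-en-2-yl)cyclohexan-1-one, via boryl ketone 9 (not isolated)
Conditions: CuCl (5 mol%), Xantphos (5 mol%), NaOtBu (7 mol%), B2pin2, MeOH (2 equiv), THF, 0 °C; then NaBO3·4H2O, THF–H2O, 0 °C → rt
Reagents that add atoms: bis(pinacolato)diboron (boron of 9), CC1(C)OB(OC1(C)C)B1OC(C)(C)C(C)(C)O1; sodium perborate (oxygen of 10), [Na+].[O-]OB=O
Why: Copper-catalysed conjugate borylation delivers boron to C6 anti to the adjacent C7 side chain (6α, trans), oxidation proceeds with retention, and the acidic C5–H settles in the all-equatorial arrangement trans to the new hydroxyl.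

**Step 7**
Reactants: 10 (2R,3S,4S,5R)-5-(TBSO)-4-[2-(TBSO)ethyl]-3-hydroxy-2-(prop-1-en-2-yl)cyclohexan-1-one
Product: 11 (2R,3S,4R,5R)-5-(TBSO)-4-[2-(TBSO)ethyl]-2-(prop-1-en-2-yl)-3-(triethylsilyloxy)cyclohexan-1-one
Conditions: TESCl, imidazole, CH2Cl2, 0 °C
Reagents that add atoms: chlorotriethylsilane, CC[Si](Cl)(CC)CC
Why: Mild silylation caps the aldol hydroxyl (no retro-aldol or dehydration) with a group that is later removed together with the primary TBS ether.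

**Step 8**
Reactants: 11 (2R,3S,4R,5R)-5-(TBSO)-4-[2-(TBSO)ethyl]-2-(prop-1-en-2-yl)-3-(triethylsilyloxy)cyclohexan-1-one; 12 vinylmagnesium bromide
Product: 13 (1R,2R,3S,4R,5R)-5-(TBSO)-4-[2-(TBSO)ethyl]-1-ethenyl-2-(prop-1-en-2-yl)-3-(triethylsilyloxy)cyclohexan-1-ol
Conditions: anhydrous CeCl3, THF, −78 °C; aq. NH4Cl
Reagents that add atoms: none
Why: Organocerium 1,2-addition avoids enolization of the acidic C5–H, and the axial C8 silyloxy group blocks axial attack, so vinyl enters equatorially, trans to the equatorial isopropenyl group, as the chair oxy-Cope requires.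

**Step 9**
Reactants: 13 (1R,2R,3S,4R,5R)-5-(TBSO)-4-[2-(TBSO)ethyl]-1-ethenyl-2-(prop-1-en-2-yl)-3-(triethylsilyloxy)cyclohexan-1-ol
Product: 16 (1Z,5E,7R,8R,9R)-9-(TBSO)-8-[2-(TBSO)ethyl]-5-methyl-7-(triethylsilyloxy)cyclodeca-1,5-dien-1-yl trifluoromethanesulfonate, via potassium alkoxide 14 (not isolated), via potassium enolate 15 (not isolated)
Conditions: KH, 18-crown-6, THF, 0 °C → rt; then PhNTf2, −78 → 0 °C
Reagents that add atoms: potassium hydride (potassium of 14 and 15), [K+].[H-]; N-phenylbis(trifluoromethanesulfonimide), O=S(=O)(N(c1ccccc1)S(=O)(=O)C(F)(F)F)C(F)(F)F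
Why: Anionic oxy-Cope rearrangement through a chair transition state with both alkenyl groups equatorial breaks C5–C10, forms C2–C3 and fixes the (E)-C4=C5 olefin and the ring-E enolate, whose O-triflation preserves that geometry (Z by CIP) while C6, C7 and C8 are untouched.

**Step 10**
Reactants: 16 (1Z,5E,7R,8R,9R)-9-(TBSO)-8-[2-(TBSO)ethyl]-5-methyl-7-(triethylsilyloxy)cyclodeca-1,5-dien-1-yl trifluoromethanesulfonate
Product: 17 (1E,5E,7R,8R,9R)-9-(TBSO)-8-[2-(TBSO)ethyl]-1,5-dimethyl-7-(triethylsilyloxy)cyclodeca-1,5-diene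
Conditions: MeZnCl (2 equiv), Pd(PPh3)4 (5 mol%), THF, 0 °C → rt
Reagents that add atoms: methylzinc chloride, C[Zn]Cl
Why: Negishi coupling of the enol triflate occurs with retention of olefin geometry, replacing the enolate oxygen by the C14 methyl and giving the (1(10)E,4E)-germacradiene.

**Step 11**
Reactants: 17 (1E,5E,7R,8R,9R)-9-(TBSO)-8-[2-(TBSO)ethyl]-1,5-dimethyl-7-(triethylsilyloxy)cyclodeca-1,5-diene
Product: 18 (1R,2E,6E,9R,10S)-9-(TBSO)-10-(2-hydroxyethyl)-3,7-dimethylcyclodeca-2,6-dien-1-ol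
Conditions: HF·pyridine, pyridine, THF, 0 °C
Reagents that add atoms: none
Why: Buffered fluoride desilylation removes the labile TES ether and the primary TBS ether much faster than the hindered secondary TBS ether at C8, and the buffer protects the acid-sensitive cyclodecadiene.

**Step 12**
Reactants: 18 (1R,2E,6E,9R,10S)-9-(TBSO)-10-(2-hydroxyethyl)-3,7-dimethylcyclodeca-2,6-dien-1-ol
Product: 20 (3aS,4R,6E,10E,11aR)-4-(TBSO)-6,10-dimethyl-3a,4,5,8,9,11a-hexahydrocyclodeca[b]furan-2(3H)-one, via lactol 19 (not isolated)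
Conditions: TEMPO (20 mol%), PhI(OAc)2 (2.5 equiv), CH2Cl2, rt
Reagents that add atoms: none
Why: TEMPO/PhI(OAc)2 oxidative lactonization oxidizes the primary alcohol selectively, the aldehyde is trapped by the C6 hydroxyl as the lactol, and this is oxidized to the trans-fused 6,12-lactone without change at C6 or C7.

**Step 13**
Reactants: 20 (3aS,4R,6E,10E,11aR)-4-(TBSO)-6,10-dimethyl-3a,4,5,8,9,11a-hexahydrocyclodeca[b]furan-2(3H)-one
Product: 22 (3aS,4R,6E,10E,11aR)-4-(TBSO)-3-[(dimethylamino)methyl]-6,10-dimethyl-3a,4,5,8,9,11a-hexahydrocyclodeca[b]furan-2(3H)-one, via lithium enolate 21 (not isolated)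
Conditions: LDA, THF, −78 °C; then CH2=NMe2+ I−, −78 °C → rt
Reagents that add atoms: lithium diisopropylamide (lithium of 21), CC(C)[N-]C(C)C.[Li+]; dimethylmethyleneiminium iodide, C=[N+](C)C.[I-]
Why: Mannich aminomethylation of the lactone enolate with Eschenmoser's salt introduces C13; the new C11 centre is inconsequential because it becomes sp2 in the next step.

**Step 14**
Reactants: 22 (3aS,4R,6E,10E,11aR)-4-(TBSO)-3-[(dimethylamino)methyl]-6,10-dimethyl-3a,4,5,8,9,11a-hexahydrocyclodeca[b]furan-2(3H)-one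
Product: 24 (3aS,4R,6E,10E,11aR)-4-(TBSO)-6,10-dimethyl-3-methylidene-3a,4,5,8,9,11a-hexahydrocyclodeca[b]furan-2(3H)-one, via methiodide 23 (not isolated)
Conditions: MeI, MeOH, rt; then aq. NaHCO3, EtOAc, rt
Reagents that add atoms: iodomethane (methyl of 23), CI
Why: Quaternization and mild-base β-elimination of trimethylamine (Hofmann-type E1cB) unveils the α-methylene lactone under conditions that neither acid-cyclize nor heat the germacradiene.

**Step 15**
Reactants: 24 (3aS,4R,6E,10E,11aR)-4-(TBSO)-6,10-dimethyl-3-methylidene-3a,4,5,8,9,11a-hexahydrocyclodeca[b]furan-2(3H)-one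
Product: 25 eupatolide, (3aR,4R,6E,10E,11aR)-4-hydroxy-6,10-dimethyl-3-methylidene-3a,4,5,8,9,11a-hexahydrocyclodeca[b]furan-2(3H)-one
Conditions: HF·pyridine, THF, 0 °C → rt
Reagents that add atoms: none
Why: Non-basic fluoride desilylation frees the 8β-hydroxyl without generating an alkoxide that could translactonize to the 8,12-olide or add to the enoate.

**Step 16**
Reactants: 25 eupatolide; 26 tigloyl chloride
Product: 27 8β-tigloyloxycostunolide, (3aR,4R,6E,10E,11aR)-6,10-dimethyl-3-methylidene-2-oxo-2,3,3a,4,5,8,9,11a-octahydrocyclodeca[b]furan-4-yl (2E)-2-methylbut-2-enoate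
Conditions: Et3N, DMAP (cat.), CH2Cl2, 0 °C → rt
Reagents that add atoms: none
Why: DMAP-catalysed acylation of the secondary alcohol proceeds with retention at C8, and the tiglate is the thermodynamically stable E isomer so it does not isomerize.

**Step 17**
Reactants: 27 8β-tigloyloxycostunolide
Product: 29 CNP0311437.1, (1R,4R,5R,6S,7R,8R,10R)-1,10:4,5-diepoxy-8-tigloyloxygermacr-11(13)-en-12,6-olide, via monoepoxide 28 (not isolated)
Conditions: dimethyldioxirane (2.3 equiv) in acetone, CH2Cl2, −20 → 0 °C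
Reagents that add atoms: dimethyldioxirane, CC1(C)OO1
Why: Neutral electrophilic epoxidation attacks only the two electron-rich trisubstituted ring olefins (not the enoates), each from its exposed peripheral face in the crown conformer with both methyls β, giving the 1β,10α- and 4α,5β-oxiranes (1R,10R and 4R,5R, as in parthenolide and 1,10-epoxyparthenolide) without acid-induced transannular cyclization.

**Compound list**
1 | (1R,5S)-2-oxabicyclo[3.3.0]oct-6-en-3-one [(3aS,6aR)-3,3a,6,6a-tetrahydro-2H-cyclopenta[b]furan-2-one] | O=C1C[C@H]2C=CC[C@H]2O1 | starting material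
2 | (1R,2S)-2-(2-hydroxyethyl)cyclopent-3-en-1-ol | OCC[C@H]1C=CC[C@H]1O | intermediate
3 | (1R,2S)-1-(TBSO)-2-[2-(TBSO)ethyl]cyclopent-3-ene | CC(C)(C)[Si](C)(C)OCC[C@H]1C=CC[C@H]1O[Si](C)(C)C(C)(C)C | intermediate
4 | (1S,2S,3R,5R)-6,6-dibromo-3-(TBSO)-2-[2-(TBSO)ethyl]bicyclo[3.1.0]hexane (CBr2 anti to both substituents) | CC(C)(C)[Si](C)(C)OCC[C@H]1[C@@H]2C(Br)(Br)[C@@H]2C[C@H]1O[Si](C)(C)C(C)(C)C | intermediate
5 | (1R,4S,5R)-2-bromo-5-(TBSO)-4-[2-(TBSO)ethyl]cyclohex-2-en-1-ol (major C1 epimer) | CC(C)(C)[Si](C)(C)OCC[C@H]1C=C(Br)[C@H](O)C[C@H]1O[Si](C)(C)C(C)(C)C | intermediate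
6 | (4S,5R)-2-bromo-5-(TBSO)-4-[2-(TBSO)ethyl]cyclohex-2-en-1-one | CC(C)(C)[Si](C)(C)OCC[C@H]1C=C(Br)C(=O)C[C@H]1O[Si](C)(C)C(C)(C)C | intermediate
7 | isopropenylboronic acid pinacol ester, 4,4,5,5-tetramethyl-2-(prop-1-en-2-yl)-1,3,2-dioxaborolane | CC(=C)B1OC(C)(C)C(C)(C)O1 | starting material
8 | (4S,5R)-5-(TBSO)-4-[2-(TBSO)ethyl]-2-(prop-1-en-2-yl)cyclohex-2-en-1-one | CC(C)(C)[Si](C)(C)OCC[C@H]1C=C(C(C)=C)C(=O)C[C@H]1O[Si](C)(C)C(C)(C)C | intermediate
9 | (2S,3S,4S,5R)-5-(TBSO)-4-[2-(TBSO)ethyl]-2-(prop-1-en-2-yl)-3-(4,4,5,5-tetramethyl-1,3,2-dioxaborolan-2-yl)cyclohexan-1-one | O=C1C[C@@H](O[Si](C)(C)C(C)(C)C)[C@@H](CCO[Si](C)(C)C(C)(C)C)[C@H](B2OC(C)(C)C(C)(C)O2)[C@H]1C(C)=C | intermediate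
10 | (2R,3S,4S,5R)-5-(TBSO)-4-[2-(TBSO)ethyl]-3-hydroxy-2-(prop-1-en-2-yl)cyclohexan-1-one | O=C1C[C@@H](O[Si](C)(C)C(C)(C)C)[C@@H](CCO[Si](C)(C)C(C)(C)C)[C@H](O)[C@H]1C(C)=C | intermediate
11 | (2R,3S,4R,5R)-5-(TBSO)-4-[2-(TBSO)ethyl]-2-(prop-1-en-2-yl)-3-(triethylsilyloxy)cyclohexan-1-one | O=C1C[C@@H](O[Si](C)(C)C(C)(C)C)[C@@H](CCO[Si](C)(C)C(C)(C)C)[C@H](O[Si](CC)(CC)CC)[C@H]1C(C)=C | intermediate
12 | vinylmagnesium bromide | C=C[Mg]Br | starting material
13 | (1R,2R,3S,4R,5R)-5-(TBSO)-4-[2-(TBSO)ethyl]-1-ethenyl-2-(prop-1-en-2-yl)-3-(triethylsilyloxy)cyclohexan-1-ol | C=C[C@]1(O)C[C@@H](O[Si](C)(C)C(C)(C)C)[C@@H](CCO[Si](C)(C)C(C)(C)C)[C@H](O[Si](CC)(CC)CC)[C@H]1C(C)=C | intermediate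
14 | potassium alkoxide of 13 | C=C[C@]1([O-])C[C@@H](O[Si](C)(C)C(C)(C)C)[C@@H](CCO[Si](C)(C)C(C)(C)C)[C@H](O[Si](CC)(CC)CC)[C@H]1C(C)=C.[K+] | intermediate
15 | potassium (1Z,5E,7R,8R,9R)-9-(TBSO)-8-[2-(TBSO)ethyl]-5-methyl-7-(triethylsilyloxy)cyclodeca-1,5-dien-1-olate | [O-]/C1=C\CC/C(C)=C/[C@@H](O[Si](CC)(CC)CC)[C@H](CCO[Si](C)(C)C(C)(C)C)[C@H](O[Si](C)(C)C(C)(C)C)C1.[K+] | intermediate
16 | (1Z,5E,7R,8R,9R)-9-(TBSO)-8-[2-(TBSO)ethyl]-5-methyl-7-(triethylsilyloxy)cyclodeca-1,5-dien-1-yl trifluoromethanesulfonate | FC(F)(F)S(=O)(=O)O/C1=C\CC/C(C)=C/[C@@H](O[Si](CC)(CC)CC)[C@H](CCO[Si](C)(C)C(C)(C)C)[C@H](O[Si](C)(C)C(C)(C)C)C1 | intermediate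
17 | (1E,5E,7R,8R,9R)-9-(TBSO)-8-[2-(TBSO)ethyl]-1,5-dimethyl-7-(triethylsilyloxy)cyclodeca-1,5-diene | C/C1=C\CC/C(C)=C/[C@@H](O[Si](CC)(CC)CC)[C@H](CCO[Si](C)(C)C(C)(C)C)[C@H](O[Si](C)(C)C(C)(C)C)C1 | intermediate
18 | (1R,2E,6E,9R,10S)-9-(TBSO)-10-(2-hydroxyethyl)-3,7-dimethylcyclodeca-2,6-dien-1-ol | C/C1=C\CC/C(C)=C/[C@@H](O)[C@H](CCO)[C@H](O[Si](C)(C)C(C)(C)C)C1 | intermediate
19 | (3aS,4R,6E,10E,11aR)-4-(TBSO)-6,10-dimethyl-2,3,3a,4,5,8,9,11a-octahydrocyclodeca[b]furan-2-ol (lactol, anomers) | C/C1=C\CC/C(C)=C/[C@H]2OC(O)C[C@@H]2[C@H](O[Si](C)(C)C(C)(C)C)C1 | intermediate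
20 | (3aS,4R,6E,10E,11aR)-4-(TBSO)-6,10-dimethyl-3a,4,5,8,9,11a-hexahydrocyclodeca[b]furan-2(3H)-one | C/C1=C\CC/C(C)=C/[C@H]2OC(=O)C[C@@H]2[C@H](O[Si](C)(C)C(C)(C)C)C1 | intermediate
21 | lithium enolate of 20 | C/C1=C\CC/C(C)=C/[C@H]2OC([O-])=C[C@@H]2[C@H](O[Si](C)(C)C(C)(C)C)C1.[Li+] | intermediate
22 | (3aS,4R,6E,10E,11aR)-4-(TBSO)-3-[(dimethylamino)methyl]-6,10-dimethyl-3a,4,5,8,9,11a-hexahydrocyclodeca[b]furan-2(3H)-one (C3 epimers) | C/C1=C\CC/C(C)=C/[C@H]2OC(=O)C(CN(C)C)[C@@H]2[C@H](O[Si](C)(C)C(C)(C)C)C1 | intermediate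
23 | trimethylammonium iodide (methiodide) of 22 | C/C1=C\CC/C(C)=C/[C@H]2OC(=O)C(C[N+](C)(C)C)[C@@H]2[C@H](O[Si](C)(C)C(C)(C)C)C1.[I-] | intermediate
24 | 8-O-TBS-eupatolide, (3aS,4R,6E,10E,11aR)-4-(TBSO)-6,10-dimethyl-3-methylidene-3a,4,5,8,9,11a-hexahydrocyclodeca[b]furan-2(3H)-one | C/C1=C\CC/C(C)=C/[C@H]2OC(=O)C(=C)[C@@H]2[C@H](O[Si](C)(C)C(C)(C)C)C1 | intermediate
25 | eupatolide (8β-hydroxycostunolide), (3aR,4R,6E,10E,11aR)-4-hydroxy-6,10-dimethyl-3-methylidene-3a,4,5,8,9,11a-hexahydrocyclodeca[b]furan-2(3H)-one | C/C1=C\CC/C(C)=C/[C@H]2OC(=O)C(=C)[C@@H]2[C@H](O)C1 | intermediate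
26 | tigloyl chloride, (2E)-2-methylbut-2-enoyl chloride | C/C=C(\C)C(=O)Cl | starting material
27 | 8β-tigloyloxycostunolide (eupatolide 8-O-tiglate) | C/C1=C\CC/C(C)=C/[C@H]2OC(=O)C(=C)[C@@H]2[C@H](OC(=O)/C(C)=C/C)C1 | intermediate
28 | (1R,10R)-1,10-epoxy-8β-tigloyloxygermacra-4E,11(13)-dien-12,6α-olide | C=C1C(=O)O[C@H]2[C@H]1[C@H](OC(=O)/C(C)=C/C)C[C@@]1(C)O[C@@H]1CC/C(C)=C/2 | intermediate
29 | CNP0311437.1, (1R,4R,5R,6S,7R,8R,10R)-1,10:4,5-diepoxy-8-[(E)-2-methylbut-2-enoyloxy]germacr-11(13)-en-12,6-olide | C=C1C(=O)O[C@H]2[C@H]1[C@H](OC(=O)/C(C)=C/C)C[C@@]1(C)O[C@@H]1CC[C@@]1(C)O[C@H]21 | target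

**Totals**
Total step count: 17. Longest linear sequence: 17 steps (from 1; 7, 12 and 26 are purchased).

**Three steps most likely to fail**

Step 9 (oxy-Cope and in-situ triflation). Risks are enolate scrambling toward C9 with loss of the C8 silyloxy group, and erosion of enolate geometry. The fallback sets out from 13 and comes back at 17. Run the oxy-Cope with KH and 18-crown-6 and quench with TMSCl/Et3N to isolate the trimethylsilyl enol ether F3, whose regio- and stereochemistry can be checked. Regenerate the enolate specifically with MeLi and trap it with diethyl chlorophosphate as the enol phosphate F4. Methylate F4 by iron-catalysed Kumada coupling (MeMgBr, Fe(acac)3, THF/NMP, −20 °C) to reach 17. This replaces the one-pot triflation and Negishi coupling by a stepwise silicon and phosphate C–O activation.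

Step 3 (ring expansion). Risks are the regiochemistry of cation capture and participation of the side-chain silyl ether. The fallback sets out from 4 and comes back at 6. Warm crude 4 in toluene (80 °C) so that the electrocyclic opening occurs with bromide return, giving the equilibrating allylic dibromide F1. Oxidize F1 with N-methylmorpholine N-oxide (MeCN, 4 Å sieves, rt), an amine-oxide oxidation of the Kornblum type. The allylic bromide isomers interconvert and the N-oxide displaces only at the unhindered carbon, so both funnel to bromoenone 6 without a free cation.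

Step 6 (conjugate borylation and oxidation). Risks are low reactivity of the α-substituted enone and base-induced elimination or aromatization. The fallback sets out from 8 and comes back at 10. Nucleophilic (Weitz–Scheffer) epoxidation with t-BuOOLi (THF, −78 → −20 °C) anti to the C7 side chain gives the epoxy ketone F2. SmI2 (THF/MeOH, −78 °C) then cleaves the Cα–O bond reductively to give aldol 10 with the same 6α-hydroxyl.

**Further compounds**
F1 | step 3 | 2,3-dibromo-5-(TBSO)-4-[2-(TBSO)ethyl]cyclohexene, (4S,5R), allylic bromide isomers | CC(C)(C)[Si](C)(C)OCC[C@H]1C=C(Br)C(Br)C[C@H]1O[Si](C)(C)C(C)(C)C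
F2 | step 6 | (1S,4R,5S,6S)-4-(TBSO)-5-[2-(TBSO)ethyl]-1-(prop-1-en-2-yl)-7-oxabicyclo[4.1.0]heptan-2-one (oxirane anti to the side chain) | O=C1C[C@@H](O[Si](C)(C)C(C)(C)C)[C@@H](CCO[Si](C)(C)C(C)(C)C)[C@@H]2O[C@]12C(C)=C
F3 | step 9 | (1Z,5E,7R,8R,9R)-9-(TBSO)-8-[2-(TBSO)ethyl]-5-methyl-7-(triethylsilyloxy)-1-(trimethylsilyloxy)cyclodeca-1,5-diene | C[Si](C)(C)O/C1=C\CC/C(C)=C/[C@@H](O[Si](CC)(CC)CC)[C@H](CCO[Si](C)(C)C(C)(C)C)[C@H](O[Si](C)(C)C(C)(C)C)C1
F4 | step 9 | (1Z,5E,7R,8R,9R)-9-(TBSO)-8-[2-(TBSO)ethyl]-5-methyl-7-(triethylsilyloxy)cyclodeca-1,5-dien-1-yl diethyl phosphate | CCOP(=O)(OCC)O/C1=C\CC/C(C)=C/[C@@H](O[Si](CC)(CC)CC)[C@H](CCO[Si](C)(C)C(C)(C)C)[C@H](O[Si](C)(C)C(C)(C)C)C1
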